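**Plan**
- Retrosynthesis: the C6 ester is removed first (acrylation, then Baylis–Hillman hydroxymethylation), then the C12 ester (oxidation of an isopropenyl CH3); ring B is cut at C6–C7 (intramolecular carbonyl-ene); ring A is cut at C4–C5 and C1–C10 (Diels–Alder).
- Forward: ring A is made first from 1,3-dimethoxy-1-(trimethylsilyloxy)butadiene (C1–C4) and an (E)-2-methyl enal whose C=C becomes C5=C10. The formyl group (future C9) is the activating group; a dimethyl acetal masks the future C6 aldehyde.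
- Enabling feature: ring A carries oxygen on C1 and C3 next to the quaternary C10. C1–C4 therefore map onto a 1,1,3-trioxygenated diene, and the cycloadduct is a 3-methoxy-enone (C1=O, C2=C3–OMe) whose only acidic site is C4, where C15 enters.
- The C9 formyl group is then turned into the C9–C8–C7=C11 chain (methylenation, hydroboration/Suzuki), and ring B closes by an isopulegol-type ene reaction.
- Stereochemistry: C5/C10 from the (E)-dienophile plus a chiral diol catalyst; C6/C7 from the chair ene transition state on the trans C5/C10 substituents; C1 and C3 from α-face hydride attack anti to the axial C14 methyl.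

Key step: step 3

Positions are cited in eudesmane numbering (ring A = C1–C5 and C10, ring B = C5–C10, C11–C13 side chain, C14 = methyl on C10, C15 = carbon on C4); α/β refer to the usual drawing with C14 β.
Remark: the enantiomer of the diol catalyst in step 3 is chosen to deliver the C5/C10 configurations drawn.

Step 1
Reactants: 1 2,2-dimethoxyacetaldehyde; 2 2-(triphenylphosphoranylidene)propanal
Product: 3 (2E)-4,4-dimethoxy-2-methylbut-2-enal
Conditions: CH2Cl2/H2O (1 as its commercial aqueous solution), rt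
Reagents that add atoms: none
Why: Wittig olefination with a formyl-stabilised ylide should give the (E)-enal, which places the formyl group trans to the acetal carbon as needed for the later C9/C6 trans relationship.

Step 2
Reactants: 4 methyl (2E)-3-methoxybut-2-enoate
Product: 5 (1E)-1,3-dimethoxy-1-(trimethylsilyloxy)buta-1,3-diene
Conditions: LDA (LiN(iPr)2), THF, −78 °C; then Me3SiCl
Reagents that add atoms: chlorotrimethylsilane C[Si](C)(C)Cl
Why: γ-Deprotonation of the β-methoxy enoate and O-silylation of the extended enolate is the standard preparation of this vinylketene acetal.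

Step 3
Reactants: 3 (2E)-4,4-dimethoxy-2-methylbut-2-enal; 5 (1E)-1,3-dimethoxy-1-(trimethylsilyloxy)buta-1,3-diene
Product: 7 (1S,6S)-6-(dimethoxymethyl)-4-methoxy-1-methyl-2-oxocyclohex-3-ene-1-carbaldehyde, via silyl ketal cycloadduct 6 (not isolated)
Conditions: trans-2,2-dimethyl-α,α,α′,α′-tetra(1-naphthyl)-1,3-dioxolane-4,5-dimethanol (20 mol%, using the enantiomer that gives (1S,6S)-7), toluene, −60 °C; then AcOH, THF/H2O, 0 °C
Reagents that add atoms: none
Why: Hydrogen-bond-catalysed normal-demand Diels–Alder reaction: the diol binds the formyl oxygen of 3, and diene 5 adds across C5=C10 in one asynchronous, concerted, suprafacial event in which its nucleophilic CH2 terminus (C4) bonds to the β-carbon C5 and its ketene acetal carbon (C1) to the α-carbon C10; mild acid then collapses the silyl ketal of 6 to the C1 ketone. The closest known reaction types are the diol-catalysed cycloadditions of 1-amino-3-siloxy dienes with α-substituted acroleins and the thermal cycloadditions of 1,1,3-trioxygenated dienes. Ring A is closed by a [4+2] cycloaddition in which both new σ bonds form on the same face of the dienophile. C10 and C5 are the new stereocentres: their relative configuration (C9 trans to C6, C14 cis to C6) follows from the (E)-geometry of 3, their absolute configuration from the enal face left open in the catalyst complex. The step needs regioselectivity (the C4 terminus of 5 is matched with the formyl-activated β-carbon), chemoselectivity for C=C over C=O (hydrogen bonding instead of a strong Lewis acid, α-branched enal) and enantioface selectivity (catalyst).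

Step 4
Reactants: 7 (1S,6S)-6-(dimethoxymethyl)-4-methoxy-1-methyl-2-oxocyclohex-3-ene-1-carbaldehyde
Product: 8 (5S,6R)-5-(dimethoxymethyl)-6-ethenyl-3-methoxy-6-methylcyclohex-2-en-1-one
Conditions: Ph3PCH3Br, KOtBu, THF, 0 °C; then 7, −78 → 0 °C
Reagents that add atoms: methyltriphenylphosphonium bromide C[P+](c1ccccc1)(c1ccccc1)c1ccccc1.[Br-]
Why: Wittig methylenation should take the aldehyde in preference to the hindered vinylogous ester carbonyl, and no stereocentre is touched.

Step 5
Reactants: 8 (5S,6R)-5-(dimethoxymethyl)-6-ethenyl-3-methoxy-6-methylcyclohex-2-en-1-one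
Product: 10 (5S,6R)-5-(dimethoxymethyl)-3-methoxy-6-methyl-6-(4-methylpent-3-en-1-yl)cyclohex-2-en-1-one, via B-alkyl-9-BBN adduct 9 (not isolated)
Conditions: 9-BBN, THF, 0 °C → rt; then PdCl2(dppf), AsPh3, Cs2CO3, Me2C=CHBr, DMF/H2O, rt
Reagents that add atoms: 1-bromo-2-methylprop-1-ene CC(C)=CBr
Why: Anti-Markovnikov hydroboration of the terminal vinyl group followed by B-alkyl Suzuki–Miyaura coupling turns the former activating formyl carbon into C9H2 and adds C8, C7 and C11–C13.

Step 6
Reactants: 10 (5S,6R)-5-(dimethoxymethyl)-3-methoxy-6-methyl-6-(4-methylpent-3-en-1-yl)cyclohex-2-en-1-one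
Product: 12 {(1R,5R,6S)-6-(dimethoxymethyl)-2-methoxy-5-methyl-5-(4-methylpent-3-en-1-yl)-4-oxocyclohex-2-en-1-yl}methyl 2,2-dimethylpropanoate, via lithium dienolate 11 (not isolated)
Conditions: LDA (LiN(iPr)2), THF/DMPU, −78 °C; then ClCH2OPiv, −78 → −20 °C
Reagents that add atoms: chloromethyl pivalate CC(C)(C)C(=O)OCCl
Why: With C10 quaternary the 3-alkoxy-enone can only be deprotonated at C4, and γ-alkylation of such extended enolates is known; the electrophile should enter anti to the C5 substituent, and the C4 configuration is lost later.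

Step 7
Reactants: 12 {(1R,5R,6S)-6-(dimethoxymethyl)-2-methoxy-5-methyl-5-(4-methylpent-3-en-1-yl)-4-oxocyclohex-2-en-1-yl}methyl 2,2-dimethylpropanoate
Product: 13 {(1R,5R,6S)-6-formyl-2-methoxy-5-methyl-5-(4-methylpent-3-en-1-yl)-4-oxocyclohex-2-en-1-yl}methyl 2,2-dimethylpropanoate
Conditions: PPTS (cat.), acetone/H2O, 40 °C
Reagents that add atoms: water O
Why: A dimethyl acetal hydrolyses far faster than a vinylogous ester, so mild acid should free only the C6 aldehyde, whose trans-diequatorial arrangement with the C10 chain is also the stable one.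

Step 8
Reactants: 13 {(1R,5R,6S)-6-formyl-2-methoxy-5-methyl-5-(4-methylpent-3-en-1-yl)-4-oxocyclohex-2-en-1-yl}methyl 2,2-dimethylpropanoate
Product: 14 6α-hydroxy-3-methoxy-15-pivaloyloxy-4βH,5αH,7αH-eudesma-2,11-dien-1-one
Conditions: ZnBr2 (1.5 equiv), CH2Cl2, 0 °C → rt
Reagents that add atoms: none
Why: Lewis-acid-promoted intramolecular carbonyl-ene reaction (citronellal-to-isopulegol type) through a chair transition state should close ring B as a trans-decalin with equatorial 6α-OH and 7β-isopropenyl, since an axial C6–O would clash with the axial C14 methyl.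

Step 9
Reactants: 14 6α-hydroxy-3-methoxy-15-pivaloyloxy-4βH,5αH,7αH-eudesma-2,11-dien-1-one
Product: 15 6α-acryloyloxy-3-methoxy-15-pivaloyloxy-4βH,5αH,7αH-eudesma-2,11-dien-1-one
Conditions: acryloyl chloride, iPr2NEt, DMAP (cat.), CH2Cl2, 0 °C
Reagents that add atoms: acryloyl chloride C=CC(=O)Cl
Why: DMAP-catalysed acylation of the only free hydroxyl installs the C6 ester early and removes any later risk of lactonisation onto C12.

Step 10
Reactants: 15 6α-acryloyloxy-3-methoxy-15-pivaloyloxy-4βH,5αH,7αH-eudesma-2,11-dien-1-one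
Product: 16 6α-acryloyloxy-3-methoxy-1-oxo-15-pivaloyloxy-4βH,5αH,7αH-eudesma-2,11(13)-dien-12-al
Conditions: SeO2 (1.2 equiv), BHT (cat.), 1,4-dioxane, 70 °C
Reagents that add atoms: selenium dioxide O=[Se]=O
Why: Riley allylic oxidation (ene reaction, then [2,3]-shift) should oxidise the isopropenyl CH3, the only allylic methyl on an electron-rich alkene, to the 2-substituted acrolein.

Step 11
Reactants: 16 6α-acryloyloxy-3-methoxy-1-oxo-15-pivaloyloxy-4βH,5αH,7αH-eudesma-2,11(13)-dien-12-al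
Product: 17 6α-acryloyloxy-3-methoxy-1-oxo-15-pivaloyloxy-4βH,5αH,7αH-eudesma-2,11(13)-dien-12-oic acid
Conditions: NaClO2, NaH2PO4, 2-methylbut-2-ene, tBuOH/H2O, 0 °C → rt
Reagents that add atoms: sodium chlorite [Na+].[O-]Cl=O
Why: Pinnick oxidation converts enals to acrylic acids without touching enol ethers or enoate esters when the hypochlorite scavenger is present.

Step 12
Reactants: 17 6α-acryloyloxy-3-methoxy-1-oxo-15-pivaloyloxy-4βH,5αH,7αH-eudesma-2,11(13)-dien-12-oic acid
Product: 18 methyl 6α-acryloyloxy-3-methoxy-1-oxo-15-pivaloyloxy-4βH,5αH,7αH-eudesma-2,11(13)-dien-12-oate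
Conditions: MeI, K2CO3, DMF, 0 °C → rt
Reagents that add atoms: iodomethane CI
Why: Carboxylate O-alkylation gives the methyl ester and avoids diazoalkanes, which would add to the acrylates.

Step 13
Reactants: 18 methyl 6α-acryloyloxy-3-methoxy-1-oxo-15-pivaloyloxy-4βH,5αH,7αH-eudesma-2,11(13)-dien-12-oate
Product: 19 methyl 6α-acryloyloxy-1β-hydroxy-3-methoxy-15-pivaloyloxy-4βH,5αH,7αH-eudesma-2,11(13)-dien-12-oate
Conditions: NaBH4, CeCl3·7H2O, MeOH/CH2Cl2, −40 °C
Reagents that add atoms: none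
Why: Luche 1,2-reduction of the vinylogous ester carbonyl should spare the enoate esters, and hydride attack from the α-face, anti to the neighbouring axial C14 methyl, sets the 1β-alcohol.

Step 14
Reactants: 19 methyl 6α-acryloyloxy-1β-hydroxy-3-methoxy-15-pivaloyloxy-4βH,5αH,7αH-eudesma-2,11(13)-dien-12-oate
Product: 20 methyl 6α-acryloyloxy-1β-(tert-butyldimethylsilyloxy)-3-methoxy-15-pivaloyloxy-4βH,5αH,7αH-eudesma-2,11(13)-dien-12-oate
Conditions: TBSOTf, 2,6-lutidine, CH2Cl2, −78 °C
Reagents that add atoms: tert-butyldimethylsilyl trifluoromethanesulfonate CC(C)(C)[Si](C)(C)OS(=O)(=O)C(F)(F)F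
Why: Silylation under non-acidic conditions blocks the allylic C1 oxygen so that it cannot ionise when the enol ether is hydrolysed.

Step 15
Reactants: 20 methyl 6α-acryloyloxy-1β-(tert-butyldimethylsilyloxy)-3-methoxy-15-pivaloyloxy-4βH,5αH,7αH-eudesma-2,11(13)-dien-12-oate
Product: 22 methyl 6α-acryloyloxy-1β-(tert-butyldimethylsilyloxy)-3-oxo-5αH,7αH-eudesma-4(15),11(13)-dien-12-oate, via β-pivaloyloxy ketone 21 (not isolated)
Conditions: 0.5 M HCl, THF, 0 °C; then Et3N, CH2Cl2, 0 °C → rt
Reagents that add atoms: water O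
Why: Enol ether hydrolysis gives the C3 ketone, and E1cB loss of pivalate from the freely rotating C15 then gives the α-methylene ketone, whereas the equatorial C1 silyloxy group is poorly aligned for elimination.

Step 16
Reactants: 22 methyl 6α-acryloyloxy-1β-(tert-butyldimethylsilyloxy)-3-oxo-5αH,7αH-eudesma-4(15),11(13)-dien-12-oate
Product: 23 methyl 6α-acryloyloxy-1β-(tert-butyldimethylsilyloxy)-3β-hydroxy-5αH,7αH-eudesma-4(15),11(13)-dien-12-oate
Conditions: NaBH4, CeCl3·7H2O, MeOH, −78 °C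
Reagents that add atoms: none
Why: Luche 1,2-reduction of the exocyclic enone with axial hydride attack from the α-face (the β-face is shielded by the axial C14 methyl) should give the equatorial 3β-alcohol.

Step 17
Reactants: 23 methyl 6α-acryloyloxy-1β-(tert-butyldimethylsilyloxy)-3β-hydroxy-5αH,7αH-eudesma-4(15),11(13)-dien-12-oate
Product: 24 methyl 1β-(tert-butyldimethylsilyloxy)-3β-hydroxy-6α-[2-(hydroxymethyl)acryloyloxy]-5αH,7αH-eudesma-4(15),11(13)-dien-12-oate
Conditions: aq. CH2O (37%), DABCO, 1,4-dioxane/H2O, rt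
Reagents that add atoms: formaldehyde C=O
Why: Morita–Baylis–Hillman hydroxymethylation can occur only at the C6 acrylate, the one enoate with an α-hydrogen, so the hydroxymethyl group is installed without a protecting group.

Step 18
Reactants: 24 methyl 1β-(tert-butyldimethylsilyloxy)-3β-hydroxy-6α-[2-(hydroxymethyl)acryloyloxy]-5αH,7αH-eudesma-4(15),11(13)-dien-12-oate
Product: 25 methyl 1β,3β-dihydroxy-6α-[2-(hydroxymethyl)acryloyloxy]-5αH,7αH-eudesma-4(15),11(13)-dien-12-oate
Conditions: HF·pyridine, pyridine, THF, 0 °C → rt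
Reagents that add atoms: none
Why: Buffered fluoride desilylation frees the 1β-hydroxyl without harming the two enoate esters or the allylic alcohol.

**Compound list**
1 | 2,2-dimethoxyacetaldehyde | COC(OC)C=O | starting material
2 | 2-(triphenylphosphoranylidene)propanal | CC(C=O)=P(c1ccccc1)(c1ccccc1)c1ccccc1 | starting material
3 | (2E)-4,4-dimethoxy-2-methylbut-2-enal | COC(OC)/C=C(\C)C=O | intermediate
4 | methyl (2E)-3-methoxybut-2-enoate | COC(=O)/C=C(/OC)C | starting material
5 | (1E)-1,3-dimethoxy-1-(trimethylsilyloxy)buta-1,3-diene | C=C(OC)/C=C(\OC)O[Si](C)(C)C | intermediate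
6 | silyl ketal cycloadduct: 6-(dimethoxymethyl)-2,4-dimethoxy-1-methyl-2-(trimethylsilyloxy)cyclohex-3-ene-1-carbaldehyde, formyl trans to dimethoxymethyl (ketal carbon configuration inconsequential) | COC(OC)[C@H]1CC(OC)=C[C@@](OC)(O[Si](C)(C)C)[C@]1(C)C=O | intermediate
7 | (1S,6S)-6-(dimethoxymethyl)-4-methoxy-1-methyl-2-oxocyclohex-3-ene-1-carbaldehyde (10β-methyl, 5αH; C9 formyl trans to C6 acetal) | COC(OC)[C@H]1CC(OC)=CC(=O)[C@]1(C)C=O | intermediate
8 | (5S,6R)-5-(dimethoxymethyl)-6-ethenyl-3-methoxy-6-methylcyclohex-2-en-1-one | COC(OC)[C@H]1CC(OC)=CC(=O)[C@]1(C)C=C | intermediate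
9 | (5S,6R)-6-[2-(9-borabicyclo[3.3.1]nonan-9-yl)ethyl]-5-(dimethoxymethyl)-3-methoxy-6-methylcyclohex-2-en-1-one | COC(OC)[C@H]1CC(OC)=CC(=O)[C@]1(C)CCB1C2CCCC1CCC2 | intermediate
10 | (5S,6R)-5-(dimethoxymethyl)-3-methoxy-6-methyl-6-(4-methylpent-3-en-1-yl)cyclohex-2-en-1-one | COC(OC)[C@H]1CC(OC)=CC(=O)[C@]1(C)CCC=C(C)C | intermediate
11 | lithium dienolate of 10 (O–C1=C2–C3(OMe)=C4) | COC(OC)[C@H]1C=C(OC)C=C(O[Li])[C@]1(C)CCC=C(C)C | intermediate
12 | {(1R,5R,6S)-6-(dimethoxymethyl)-2-methoxy-5-methyl-5-(4-methylpent-3-en-1-yl)-4-oxocyclohex-2-en-1-yl}methyl 2,2-dimethylpropanoate (C15 α on C4) | COC(OC)[C@H]1[C@H](COC(=O)C(C)(C)C)C(OC)=CC(=O)[C@]1(C)CCC=C(C)C | intermediate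
13 | {(1R,5R,6S)-6-formyl-2-methoxy-5-methyl-5-(4-methylpent-3-en-1-yl)-4-oxocyclohex-2-en-1-yl}methyl 2,2-dimethylpropanoate | O=C[C@H]1[C@H](COC(=O)C(C)(C)C)C(OC)=CC(=O)[C@]1(C)CCC=C(C)C | intermediate
14 | 6α-hydroxy-3-methoxy-15-pivaloyloxy-4βH,5αH,7αH-eudesma-2,11-dien-1-one | O[C@@H]1[C@H]2[C@H](COC(=O)C(C)(C)C)C(OC)=CC(=O)[C@]2(C)CC[C@H]1C(C)=C | intermediate
15 | 6α-acryloyloxy-3-methoxy-15-pivaloyloxy-4βH,5αH,7αH-eudesma-2,11-dien-1-one | C=CC(=O)O[C@@H]1[C@H]2[C@H](COC(=O)C(C)(C)C)C(OC)=CC(=O)[C@]2(C)CC[C@H]1C(C)=C | intermediate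
16 | 6α-acryloyloxy-3-methoxy-1-oxo-15-pivaloyloxy-4βH,5αH,7αH-eudesma-2,11(13)-dien-12-al | C=CC(=O)O[C@@H]1[C@H]2[C@H](COC(=O)C(C)(C)C)C(OC)=CC(=O)[C@]2(C)CC[C@H]1C(=C)C=O | intermediate
17 | 6α-acryloyloxy-3-methoxy-1-oxo-15-pivaloyloxy-4βH,5αH,7αH-eudesma-2,11(13)-dien-12-oic acid | C=CC(=O)O[C@@H]1[C@H]2[C@H](COC(=O)C(C)(C)C)C(OC)=CC(=O)[C@]2(C)CC[C@H]1C(=C)C(=O)O | intermediate
18 | methyl 6α-acryloyloxy-3-methoxy-1-oxo-15-pivaloyloxy-4βH,5αH,7αH-eudesma-2,11(13)-dien-12-oate | C=CC(=O)O[C@@H]1[C@H]2[C@H](COC(=O)C(C)(C)C)C(OC)=CC(=O)[C@]2(C)CC[C@H]1C(=C)C(=O)OC | intermediate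
19 | methyl 6α-acryloyloxy-1β-hydroxy-3-methoxy-15-pivaloyloxy-4βH,5αH,7αH-eudesma-2,11(13)-dien-12-oate | C=CC(=O)O[C@@H]1[C@H]2[C@H](COC(=O)C(C)(C)C)C(OC)=C[C@@H](O)[C@]2(C)CC[C@H]1C(=C)C(=O)OC | intermediate
20 | methyl 6α-acryloyloxy-1β-(tert-butyldimethylsilyloxy)-3-methoxy-15-pivaloyloxy-4βH,5αH,7αH-eudesma-2,11(13)-dien-12-oate | C=CC(=O)O[C@@H]1[C@H]2[C@H](COC(=O)C(C)(C)C)C(OC)=C[C@@H](O[Si](C)(C)C(C)(C)C)[C@]2(C)CC[C@H]1C(=C)C(=O)OC | intermediate
21 | methyl 6α-acryloyloxy-1β-(tert-butyldimethylsilyloxy)-3-oxo-15-pivaloyloxy-4βH,5αH,7αH-eudesm-11(13)-en-12-oate | C=CC(=O)O[C@@H]1[C@H]2[C@H](COC(=O)C(C)(C)C)C(=O)C[C@@H](O[Si](C)(C)C(C)(C)C)[C@]2(C)CC[C@H]1C(=C)C(=O)OC | intermediate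
22 | methyl 6α-acryloyloxy-1β-(tert-butyldimethylsilyloxy)-3-oxo-5αH,7αH-eudesma-4(15),11(13)-dien-12-oate | C=CC(=O)O[C@@H]1[C@H]2C(=C)C(=O)C[C@@H](O[Si](C)(C)C(C)(C)C)[C@]2(C)CC[C@H]1C(=C)C(=O)OC | intermediate
23 | methyl 6α-acryloyloxy-1β-(tert-butyldimethylsilyloxy)-3β-hydroxy-5αH,7αH-eudesma-4(15),11(13)-dien-12-oate | C=CC(=O)O[C@@H]1[C@H]2C(=C)[C@@H](O)C[C@@H](O[Si](C)(C)C(C)(C)C)[C@]2(C)CC[C@H]1C(=C)C(=O)OC | intermediate
24 | methyl 1β-(tert-butyldimethylsilyloxy)-3β-hydroxy-6α-[2-(hydroxymethyl)acryloyloxy]-5αH,7αH-eudesma-4(15),11(13)-dien-12-oate | C=C(CO)C(=O)O[C@@H]1[C@H]2C(=C)[C@@H](O)C[C@@H](O[Si](C)(C)C(C)(C)C)[C@]2(C)CC[C@H]1C(=C)C(=O)OC | intermediate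
25 | methyl 1β,3β-dihydroxy-6α-[2-(hydroxymethyl)acryloyloxy]-5αH,7αH-eudesma-4(15),11(13)-dien-12-oate | C=C(CO)C(=O)O[C@@H]1[C@H]2C(=C)[C@@H](O)C[C@@H](O)[C@]2(C)CC[C@H]1C(=C)C(=O)OC | target

**Step count**
Total: 18 steps. Longest linear sequence: 17 steps (step 1, then steps 3–18; step 2 is a one-step branch).

**Steps most likely to fail**

Step 3 (cycloaddition). The diene may add to the formyl C=O instead of the C=C (hetero-Diels–Alder), a stepwise Michael-type addition may stop at the open-chain adduct, or enantioface discrimination may be poor. Fallback, from 3 back to 8: 3 is combined under catalysis by the same diol (used as whichever enantiomer delivers F1) with commercial (E)-1-(dimethylamino)-3-(tert-butyldimethylsilyloxy)buta-1,3-diene, the diene class for which this catalysis with α-substituted acroleins is established, to give the amino silyl enol ether cycloadduct F1. Dilute HF in MeCN converts it into the cyclohexenone aldehyde F2. Methylenation as in step 4 gives the vinyl enone F3, H2O2/NaOH the epoxy ketone F4, and Pd(PPh3)4 with 1,2-bis(diphenylphosphino)ethane isomerises this to the cyclohexane-1,3-dione F5. HC(OMe)3/MeOH/camphorsulfonic acid then forms the enol ether at the unhindered carbonyl, which is 8.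

Step 6 (γ-alkylation). The extended enolate may be alkylated at C2 or on oxygen instead of at C4. Fallback, from 10 back to 12: 10 is converted with TBSOTf/Et3N into the silyl dienol ether F6, which reacts at its γ-terminus with aqueous formaldehyde under Yb(OTf)3 (vinylogous Mukaiyama aldol) to give the γ-hydroxymethyl vinylogous ester F7. Pivaloyl chloride/pyridine then gives 12.

Step 8 (ene cyclisation). C5 may epimerise before ring closure, the enol ether carbon C2 may attack the activated aldehyde, or the axial C6 alcohol may form. Fallback, from 12 back to 14: 12 undergoes ene-type allylic chlorination of its trisubstituted alkene (Ca(OCl)2, CO2, CH2Cl2/H2O) to the secondary allylic chloride F8. Acetal hydrolysis as in step 7 gives the chloro aldehyde F9, and CrCl2 in THF closes ring B by intramolecular Nozaki–Hiyama allylation through a chair transition state, giving 14.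

Further compounds
F1 | step 3 | 2-(dimethylamino)-6-(dimethoxymethyl)-1-methyl-4-(tert-butyldimethylsilyloxy)cyclohex-3-ene-1-carbaldehyde (amino group cis to formyl, formyl trans to dimethoxymethyl) | COC(OC)[C@H]1CC(O[Si](C)(C)C(C)(C)C)=C[C@H](N(C)C)[C@]1(C)C=O
F2 | step 3 | 6-(dimethoxymethyl)-1-methyl-4-oxocyclohex-2-ene-1-carbaldehyde (10β-methyl, 5αH) | COC(OC)[C@H]1CC(=O)C=C[C@]1(C)C=O
F3 | step 3 | 5-(dimethoxymethyl)-4-ethenyl-4-methylcyclohex-2-en-1-one (10β-methyl, 5αH) | COC(OC)[C@H]1CC(=O)C=C[C@]1(C)C=C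
F4 | step 3 | 1α,2α-epoxide of F3 (2,3-epoxy ketone) | COC(OC)[C@H]1CC(=O)[C@@H]2O[C@@H]2[C@]1(C)C=C
F5 | step 3 | 5-(dimethoxymethyl)-4-ethenyl-4-methylcyclohexane-1,3-dione (10β-methyl, 5αH) | COC(OC)[C@H]1CC(=O)CC(=O)[C@]1(C)C=C
F6 | step 6 | tert-butyldimethylsilyl dienol ether of 10 (C1–OSi, C1=C2, C3(OMe)=C4) | COC(OC)[C@H]1C=C(OC)C=C(O[Si](C)(C)C(C)(C)C)[C@]1(C)CCC=C(C)C
F7 | step 6 | (4R,5S,6R)-5-(dimethoxymethyl)-4-(hydroxymethyl)-3-methoxy-6-methyl-6-(4-methylpent-3-en-1-yl)cyclohex-2-en-1-one | COC(OC)[C@H]1[C@H](CO)C(OC)=CC(=O)[C@]1(C)CCC=C(C)C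
F8 | step 8 | 12 with its side chain changed to 3-chloro-4-methylpent-4-en-1-yl (both epimers at the chlorinated carbon) | COC(OC)[C@H]1[C@H](COC(=O)C(C)(C)C)C(OC)=CC(=O)[C@]1(C)CCC(Cl)C(C)=C
F9 | step 8 | 13 with its side chain changed to 3-chloro-4-methylpent-4-en-1-yl (both epimers at the chlorinated carbon) | O=C[C@H]1[C@H](COC(=O)C(C)(C)C)C(OC)=CC(=O)[C@]1(C)CCC(Cl)C(C)=C
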